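Follow one X: it stays X or ends in L. Follow one J: it stays J or stands as a chain, Z or Z.G. So in each flask the average length is X charged per J charged, times the fraction of X reacted, divided by the fraction of J reacted.

    X + J → Z + L (k1 = 0.157 M⁻¹ min⁻¹)
    Z + G → Z.G (k2 = 7.68 M⁻¹ min⁻¹)
    X + Z → L + Z, rate k3*[Z]*[X] (k3 = 1.77 M⁻¹ min⁻¹)

- dusk: X 1.1 M; G 0.0110 M; J 28 mM; time 80 min
- dawn: X 0.60 M; G 0.0110 M; J 28 mM; time 80 min

- the average divides the monomer in chains by the number of chains begun, living and dead together
- run time (dusk): 80 min

- which of the two ends with the longer chains by the average number of monomer units in a chain (chains begun, living or dead) ("neither" if they lie within 10%) (dusk / dawn / neither)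
- average number of monomer units in a chain (chains begun, living or dead) at the end, dusk
- average number of monomer units in a chain (chains begun, living or dead) at the end, dawn

- X charged per J charged is 39.3 in dusk and 21.4 in dawn. I carry this charge ratio and need just the two fractions beside it.
- For a first pass I count every J as a chain begun, so the fraction of J reacted is taken as one.
- Each G kills one Z, and G is charged at 39.3% of J, less than J, so I expect 60.7% of the ends to stay alive. The half-life of Z by step 2 alone at the dusk charges is 8.2 min, shorter than the run of 80 min, so I take this killing as an early event.
- X then falls in a pseudo-first-order way at k3 times the surviving ends, 0.0301 min⁻¹ in both flasks. That gives a fraction reacted of 91.0% and lengths of 35.8 for dusk and 19.5 for dawn.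
- The weak link is that the ends do not stand there from the start. With X held at its charge, a J waits about 5.79 min in dusk and 10.6 min in dawn, longer in dawn, where less X is charged.
- Taking each wait off the run gives fractions of 89.3% for dusk and 87.6% for dawn. I commit to 35.1 for dusk and 18.8 for dawn, so dusk has the longer chains.
- The forecast says dusk, with 35.5 for dusk and 19.2 for dawn, a little longer than mine in both, and it calls the length “set mainly by the monomer charge divided by about 0.028 M of chains”.

After the run:

- The flask gives dusk, with 35.5 for dusk and 19.3 for dawn.
- With the other amounts and the time held, dawn's length has moved by 1.93 at X of 0.540 M or 0.660 M, or at J of 21.5 mM or 33.9 mM.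
- At the end of dawn, L is 87.1% of the X charged and 3.1% of the J charged is left, so the charge ratio gives 19.2.
- In the dusk recipe with 0.070 M of J, the charge ratio is 15.7. L reaches 99.9% of the X charged and 8.3% of the J charged is left, so the ratio gives 17.1, and that flask gives 17.1.

(The numbers of this flask stand for no real mixture, and the outcome is calculated.)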